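**Retrosynthetic overview**
1. Bisoflavolin M (12) comes from its pentamethyl ether 11 by global O-demethylation.
2. 11 is cut at both C3–C1' bonds (pyranone C3 to the para-phenylene ring and to the 3',4'-dioxygenated ring) and at both O1–C2 bonds. This gives two molecules of enaminone 4 and the arene-bis(diazonium) salt 9, joined in one three-component photoredox arylation/annulation.
3. Enabling feature: both halves carry the same 8-chloro-5,7-dioxygenated benzo-γ-pyranone (rings A/C). C3 of each pyranone is the α-carbon of a vinylogous ester (O1–C2=C3–C4=O), which in the open-chain enaminone is the radical-accepting carbon. Each C1' lies para to an ether oxygen, where a diazonium group is stable and can come from a nitro group.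
4. 9 comes from an SNAr diaryl ether synthesis (5 + 6), nitro reduction and twofold diazotisation. 4 comes from 2-chloro-3,5-dimethoxyphenol (1) by ortho-acylation and DMF-DMA condensation, which places Cl next to the future O1 (C8).
5. Ring order: the four benzene rings are bought, the diaryl ether link is made first, and the two pyranone C rings are closed last, together, in the key step.

Key step: step 6

Remark: the target has no stereocentre and no hindered axis, so it is achiral and no stereocontrol is needed; 2-chloro-3,5-dimethoxyphenol is assumed to be a purchasable compound.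

**Step 1**
Reactants: 1 2-chloro-3,5-dimethoxyphenol
Product: 3 1-(3-chloro-2-hydroxy-4,6-dimethoxyphenyl)ethan-1-one, via 2-chloro-3,5-dimethoxyphenyl acetate 2 (not isolated)
Conditions: Ac2O, BF3·OEt2, AcOH, 90 °C; then H2O
Reagents that add atoms: acetic anhydride CC(=O)OC(C)=O
Why: BF3-promoted O-acetylation and Fries rearrangement should deliver the acetyl group to C6, the only free position ortho to the hydroxyl because C2 carries chlorine, so that chlorine sits next to the phenol that later becomes O1.

**Step 2**
Reactants: 3 1-(3-chloro-2-hydroxy-4,6-dimethoxyphenyl)ethan-1-one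
Product: 4 (E)-1-(3-chloro-2-hydroxy-4,6-dimethoxyphenyl)-3-(dimethylamino)prop-2-en-1-one
Conditions: DMF-DMA (3 equiv), toluene, 95 °C
Reagents that add atoms: N,N-dimethylformamide dimethyl acetal COC(OC)N(C)C
Why: Condensation of the methyl ketone with the amide acetal (enaminone formation) is standard for 2-hydroxyacetophenones and should give the E-enaminone, with the phenol left free and hydrogen-bonded to the carbonyl.

**Step 3**
Reactants: 5 2-methoxy-5-nitrophenol; 6 1-fluoro-4-nitrobenzene
Product: 7 1-methoxy-4-nitro-2-(4-nitrophenoxy)benzene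
Conditions: K2CO3, DMF, 90 °C
Reagents that add atoms: none
Why: SNAr (addition–elimination) of the phenoxide on the para-nitro-activated aryl fluoride should form the diaryl ether, with the two nitro groups (masked diazonium groups) para to OAr on one ring and para to OMe on the other, as the target requires.

**Step 4**
Reactants: 7 1-methoxy-4-nitro-2-(4-nitrophenoxy)benzene
Product: 8 3-(4-aminophenoxy)-4-methoxyaniline
Conditions: H2 (1 atm), 10% Pd/C, EtOAc–EtOH, rt
Reagents that add atoms: none
Why: Catalytic hydrogenation of nitroarenes should reduce both nitro groups while the diaryl ether and the methyl ether stay intact.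

**Step 5**
Reactants: 8 3-(4-aminophenoxy)-4-methoxyaniline
Product: 9 3-(4-diazoniophenoxy)-4-methoxybenzenediazonium bis(tetrafluoroborate)
Conditions: t-BuONO (2.4 equiv), 48% aq. HBF4 (5 equiv), EtOH, 0 °C; precipitation with Et2O
Reagents that add atoms: tert-butyl nitrite CC(C)(C)ON=O; tetrafluoroboric acid [H+].F[B-](F)(F)F
Why: Twofold diazotisation in strong acid should give the bis(diazonium) salt, since para-alkoxy- and para-aryloxy-arenediazonium tetrafluoroborates are isolable and the acid suppresses triazene formation.

**Step 6**
Reactants: 4 (E)-1-(3-chloro-2-hydroxy-4,6-dimethoxyphenyl)-3-(dimethylamino)prop-2-en-1-one (2.5 equiv); 9 3-(4-diazoniophenoxy)-4-methoxybenzenediazonium bis(tetrafluoroborate)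
Product: 11 8-chloro-3-[4-[5-(8-chloro-5,7-dimethoxy-4-oxo-4H-chromen-3-yl)-2-methoxyphenoxy]phenyl]-5,7-dimethoxy-4H-chromen-4-one, via bis(2-dimethylaminochroman-4-one) aminal 10 (not isolated)
Conditions: eosin Y (5 mol %), DMSO, green LEDs (530 nm), 20 °C, Ar
Reagents that add atoms: none
Why: Photoexcited eosin Y reduces each diazonium group of 9 to an aryl radical (loss of N2), which adds to the α-carbon of the push–pull enaminone 4 (the future C3); the α-amino radical so formed is oxidised to an iminium ion by the eosin radical cation or by a further diazonium ion (radical chain), the chelated phenol adds to the iminium carbon to give aminal 10, and loss of dimethylamine aromatises the γ-pyranone, the sequence running at both ends of 9. The closest known reaction type is the visible-light Meerwein-type arylation/chromone annulation of o-hydroxyaryl enaminones with arenediazonium salts to isoflavones, used here twice on one arene-bis(diazonium). Each of the two pyranone rings closes by 6-exo-trig attack of the phenolic oxygen on the iminium carbon (O1–C2 bond), followed by β-elimination of HNMe2. No stereocentre persists: the C2/C3 centres of 10 are erased by the elimination and 11 is achiral. The step needs C-arylation at the enaminone α-carbon in preference to ionic azo coupling there or radical attack on the A ring, which the polarity-matched addition to a nitrogen-stabilised radical and the weak electrophilicity of the two donor-substituted (para-OAr and para-OMe) diazonium groups should secure; it also needs closure through the oxygen next to C–Cl, which is secured because 4 has only that one free hydroxyl, so chlorine must end at C8. The electron-rich C–Cl bonds lie far outside the reducing power of the photocatalyst, and the excess of 4 should drive both ends to completion.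

**Step 7**
Reactants: 11 8-chloro-3-[4-[5-(8-chloro-5,7-dimethoxy-4-oxo-4H-chromen-3-yl)-2-methoxyphenoxy]phenyl]-5,7-dimethoxy-4H-chromen-4-one
Product: 12 Bisoflavolin M
Conditions: BBr3 (15 equiv), CH2Cl2, −78 °C → rt; then H2O
Reagents that add atoms: none
Why: Lewis-acid cleavage of aryl methyl ethers with BBr3 should free all five phenols (the two peri 5-O-methyl groups first, by chelation to C4=O), while the diaryl ether, the aryl chlorides and the pyranone rings are expected to withstand these anhydrous conditions.

**Compound list**
1 | 2-chloro-3,5-dimethoxyphenol | COc1cc(O)c(Cl)c(OC)c1 | starting material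
2 | 2-chloro-3,5-dimethoxyphenyl acetate (formed in the flask, not isolated) | COc1cc(OC(C)=O)c(Cl)c(OC)c1 | intermediate
3 | 1-(3-chloro-2-hydroxy-4,6-dimethoxyphenyl)ethan-1-one | CC(=O)c1c(O)c(Cl)c(OC)cc1OC | intermediate
4 | (E)-1-(3-chloro-2-hydroxy-4,6-dimethoxyphenyl)-3-(dimethylamino)prop-2-en-1-one | CN(C)/C=C/C(=O)c1c(O)c(Cl)c(OC)cc1OC | intermediate
5 | 2-methoxy-5-nitrophenol | COc1ccc(cc1O)[N+](=O)[O-] | starting material
6 | 1-fluoro-4-nitrobenzene | O=[N+]([O-])c1ccc(F)cc1 | starting material
7 | 1-methoxy-4-nitro-2-(4-nitrophenoxy)benzene | COc1ccc(cc1Oc1ccc(cc1)[N+](=O)[O-])[N+](=O)[O-] | intermediate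
8 | 3-(4-aminophenoxy)-4-methoxyaniline | COc1ccc(N)cc1Oc1ccc(N)cc1 | intermediate
9 | 3-(4-diazoniophenoxy)-4-methoxybenzenediazonium bis(tetrafluoroborate) | COc1ccc(cc1Oc1ccc(cc1)[N+]#N)[N+]#N.F[B-](F)(F)F.F[B-](F)(F)F | intermediate
10 | 8-chloro-3-[4-[5-(8-chloro-2-(dimethylamino)-5,7-dimethoxy-4-oxochroman-3-yl)-2-methoxyphenoxy]phenyl]-2-(dimethylamino)-5,7-dimethoxychroman-4-one (formed in the flask, not isolated; diastereomer mixture, all four stereocentres transient and uncontrolled) | O=C1C(c2ccc(Oc3cc(C4C(N(C)C)Oc5c(Cl)c(OC)cc(OC)c5C4=O)ccc3OC)cc2)C(N(C)C)Oc2c(Cl)c(OC)cc(OC)c12 | intermediate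
11 | 8-chloro-3-[4-[5-(8-chloro-5,7-dimethoxy-4-oxo-4H-chromen-3-yl)-2-methoxyphenoxy]phenyl]-5,7-dimethoxy-4H-chromen-4-one | O=c1c(-c2ccc(Oc3cc(-c4coc5c(Cl)c(OC)cc(OC)c5c4=O)ccc3OC)cc2)coc2c(Cl)c(OC)cc(OC)c12 | intermediate
12 | Bisoflavolin M, 8-chloro-3-[4-[5-(8-chloro-5,7-dihydroxy-4-oxo-4H-chromen-3-yl)-2-hydroxyphenoxy]phenyl]-5,7-dihydroxy-4H-chromen-4-one (achiral) | O=c1c(-c2ccc(Oc3cc(-c4coc5c(Cl)c(O)cc(O)c5c4=O)ccc3O)cc2)coc2c(Cl)c(O)cc(O)c12 | target

**Step count and risks**
Total steps: 7. Longest linear sequence: 5 (steps 3, 4, 5, 6, 7); the other branch is steps 1 and 2.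

Steps most likely to fail:

1. Step 6. One diazonium group may be lost by hydrodediazoniation before the second C–C bond forms, or ionic azo coupling at the enaminone α-carbon may outrun the radical pathway, so that the twofold annulation stalls at one end. The fallback sets out from 4 and 8 and returns at 11 by a twofold Suzuki–Miyaura coupling. Enaminone 4 would be cyclised with I2 (CHCl3, rt; iodocyclisation with loss of dimethylamine) to 8-chloro-3-iodo-5,7-dimethoxy-4H-chromen-4-one F1. Dianiline 8 would be converted by Sandmeyer-type borylation (t-BuONO, B2pin2, MeCN, rt) into 2-[4-methoxy-3-[4-(4,4,5,5-tetramethyl-1,3,2-dioxaborolan-2-yl)phenoxy]phenyl]-4,4,5,5-tetramethyl-1,3,2-dioxaborolane F2. Coupling of F1 (2.3 equiv) and F2 with Pd(dppf)Cl2, K2CO3, dioxane–H2O at 80 °C should form the same two C3–C1' bonds and give 11; the electron-rich C8–Cl bonds should not undergo oxidative addition under these conditions.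

2. Step 7. Cleavage may stop short at the 7-O and 4'-O methyl groups as partly demethylated boron chelates precipitate. Prolonged acid exposure could also open and reclose the pyranone, moving chlorine from C8 to C6 (Wessely–Moser-type isomerisation). The fallback sets out from 11 and returns at 12 by a staged deprotection with two different cleavage modes. BCl3 (CH2Cl2, 0 °C) should remove only the two peri 5-O-methyl groups by chelation to C4=O, giving 8-chloro-3-[4-[5-(8-chloro-5-hydroxy-7-methoxy-4-oxo-4H-chromen-3-yl)-2-methoxyphenoxy]phenyl]-5-hydroxy-7-methoxy-4H-chromen-4-one F3, which would be isolated. The three remaining methyl ethers would then be cleaved by SN2 attack of a soft nucleophile with AlCl3/EtSH (CH2Cl2, 0 °C → rt), a homogeneous, non-protic, low-temperature system that should give 12 without ring opening.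

3. Step 1. Acylation may occur para to the hydroxyl (between the two methoxy groups), or the Lewis acid may demethylate the methoxy group ortho to the new carbonyl. The fallback sets out from 1 and returns at 3 by a Houben–Hoesch reaction. MeCN, ZnCl2 and HCl gas in Et2O at 0 °C should give, by ortho delivery of the nitrilium electrophile from the zinc phenolate, 1-(3-chloro-2-hydroxy-4,6-dimethoxyphenyl)ethan-1-iminium chloride F4 as a precipitate. Hydrolysis in water at 90 °C should then give 3.

**Further compounds**
F1 | step 6 | 8-chloro-3-iodo-5,7-dimethoxy-4H-chromen-4-one | COc1cc(OC)c2c(c1Cl)occ(I)c2=O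
F2 | step 6 | 2-[4-methoxy-3-[4-(4,4,5,5-tetramethyl-1,3,2-dioxaborolan-2-yl)phenoxy]phenyl]-4,4,5,5-tetramethyl-1,3,2-dioxaborolane | COc1ccc(cc1Oc1ccc(cc1)B1OC(C)(C)C(C)(C)O1)B1OC(C)(C)C(C)(C)O1
F3 | step 7 | 8-chloro-3-[4-[5-(8-chloro-5-hydroxy-7-methoxy-4-oxo-4H-chromen-3-yl)-2-methoxyphenoxy]phenyl]-5-hydroxy-7-methoxy-4H-chromen-4-one | O=c1c(-c2ccc(Oc3cc(-c4coc5c(Cl)c(OC)cc(O)c5c4=O)ccc3OC)cc2)coc2c(Cl)c(OC)cc(O)c12
F4 | step 1 | 1-(3-chloro-2-hydroxy-4,6-dimethoxyphenyl)ethan-1-iminium chloride | CC(=[NH2+])c1c(O)c(Cl)c(OC)cc1OC.[Cl-]
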